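**Strategy.** The synthesis rests on disconnecting the bond between the lactone O–CH carbon (C-2) and the adjacent ring CH (C-3), the bond shared by cyclopentane ring A and the α-methylene-γ-butyrolactone. A Mo(CO)6-mediated allenic hetero-Pauson–Khand cyclocarbonylation joins a C-2 aldehyde, the inner π bond of a 1,2-propadienyl group on C-4 and CO: in one operation it closes ring A and the lactone (C-2–C-3, C-18–C-20 and C-20–O bonds), installs the exocyclic methylene and sets both stereocentres cis. The precursor is a trans-fused bicyclo[5.4.0]undecene (rings B and C) bearing a silylated tertiary allenyl carbinol next to a quaternary carbon with CH2OAc and CH2CHO arms.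

Key step: step 12

Remark on locants: atoms are numbered on the cyathane skeleton of the target (ring A: C-1 to C-4 and C-9; ring B: C-4 to C-9; ring C: C-5, C-6 and C-10 to C-14; CH3-15 on C-12, CH3-16 on C-6, C-17 on C-9, C-18, C-19 (=CH2) and C-20 (C=O) on C-3); α is the face of H-5, β that of CH3-16, and the same locants are used in the text for the corresponding atoms of all intermediates.

Assumption: in step 3 the enantiomer of the phosphoramidite ligand that gives (S)-7 is used, the sense of induction being taken from the accepted model for this catalyst class; aldehyde 8, sold as an aqueous solution, is used as the anhydrous monomer after extraction and distillation.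

**Step 1**
Reactants: 1 3-methylbut-3-en-1-ol
Product: 2 4-iodo-2-methylbut-1-ene
Conditions: I2, PPh3, imidazole, CH2Cl2, 0 °C → rt
Reagents that add atoms: iodine, II
Why: Appel-type iodination converts the primary homoallylic alcohol into the iodide by SN2 displacement of the alkoxyphosphonium ion without touching the 1,1-disubstituted alkene, and no stereocentre is formed.

**Step 2**
Reactants: 3 3-ethoxycyclohex-2-en-1-one; 4 allylmagnesium bromide
Product: 6 3-(prop-2-en-1-yl)cyclohex-2-en-1-one, via tertiary allylic alcohol 5 (not isolated)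
Conditions: THF, 0 °C; then 1 M aq. HCl, 0 °C, short contact
Reagents that add atoms: none
Why: Stork–Danheiser sequence in which 1,2-addition of the Grignard reagent to the vinylogous ester gives 5, which in cold dilute acid ionises, is hydrated at the enol ether carbon and loses ethanol to give the transposed 3-substituted enone, the mild acid keeping the skipped diene out of conjugation.

**Step 3**
Reactants: 6 3-(prop-2-en-1-yl)cyclohex-2-en-1-one
Product: 7 (3S)-3-methyl-3-(prop-2-en-1-yl)cyclohexan-1-one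
Conditions: Me3Al (1.4 equiv), Cu(O2CC4H3S) (copper thiophene-2-carboxylate, 2 mol %), chiral biphenol-based bis(1-arylethyl)amine phosphoramidite (4 mol %), Et2O, −30 °C; then 1 M aq. HCl
Reagents that add atoms: trimethylaluminium, C[Al](C)C
Why: Copper-catalysed asymmetric conjugate addition of Me3Al to the β-substituted enone creates the quaternary C-6 centre, whose (S) configuration is set by the chiral ligand on the methylcopper species that selects one enone face.

**Step 4**
Reactants: 7 (3S)-3-methyl-3-(prop-2-en-1-yl)cyclohexan-1-one; 8 2,2-dimethoxyacetaldehyde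
Product: 11 (2E,5S)-2-(2,2-dimethoxyethylidene)-5-methyl-5-(prop-2-en-1-yl)cyclohexan-1-one, via aldol adduct 9 (not isolated), via mesylate 10 (not isolated)
Conditions: LiN(i-Pr)2, THF, −78 °C; 8; then MsCl, Et3N, −78 °C → rt
Reagents that add atoms: none
Why: Directed aldol condensation in which the amide base removes the less hindered α-proton (the CH2 remote from the quaternary carbon), the lithium enolate adds to the aldehyde and mesylation with E1cB elimination gives the (E)-alkylidene ketone, which blocks C-9 and carries C-1/C-2 as a masked aldehyde without leaving a new stereocentre.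

**Step 5**
Reactants: 11 (2E,5S)-2-(2,2-dimethoxyethylidene)-5-methyl-5-(prop-2-en-1-yl)cyclohexan-1-one; 2 4-iodo-2-methylbut-1-ene
Product: 12 (2E,5S)-2-(2,2-dimethoxyethylidene)-5-methyl-6-(3-methylbut-3-en-1-yl)-5-(prop-2-en-1-yl)cyclohexan-1-one (both C-6 epimers)
Conditions: LiN(i-Pr)2, THF, −78 °C; HMPA, 2, −78 → 0 °C
Reagents that add atoms: none
Why: Kinetic α′-deprotonation of the enone at its only α′-CH2 and SN2 alkylation of the cross-conjugated lithium dienolate by the primary iodide in the presence of HMPA attaches the C-10 to C-12 chain, the new C-5 centre being formed without control and corrected in step 7.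

**Step 6**
Reactants: 12 (2E,5S)-2-(2,2-dimethoxyethylidene)-5-methyl-6-(3-methylbut-3-en-1-yl)-5-(prop-2-en-1-yl)cyclohexan-1-one
Product: 13 (2E,4aS)-2-(2,2-dimethoxyethylidene)-4a,7-dimethyl-2,3,4,4a,5,8,9,9a-octahydro-1H-benzo[7]annulen-1-one (both 9a epimers)
Conditions: second-generation Grubbs catalyst RuCl2(=CHPh)(PCy3)(H2IMes) (5 mol %), CH2Cl2, 40 °C
Reagents that add atoms: none
Why: Ring-closing olefin metathesis between the allyl group and the 1,1-disubstituted alkene closes seven-membered ring C as its trisubstituted C-12=C-13 alkene with loss of ethene, the electron-poor alkylidene ketone being inert to the ruthenium carbene and both C-5 epimers being able to cyclise.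

**Step 7**
Reactants: 13 (2E,4aS)-2-(2,2-dimethoxyethylidene)-4a,7-dimethyl-2,3,4,4a,5,8,9,9a-octahydro-1H-benzo[7]annulen-1-one
Product: 15 (2E,4aS,9aS)-2-(2,2-dimethoxyethylidene)-4a,7-dimethyl-2,3,4,4a,5,8,9,9a-octahydro-1H-benzo[7]annulen-1-one, via lithium dienolate 14 (not isolated)
Conditions: LiN(i-Pr)2, THF, −78 → −40 °C; then AcOH in THF, −78 °C
Reagents that add atoms: none
Why: Deprotonation at C-5, the only α′-hydrogen, converges both epimers on the same dienolate 14, and kinetic enolate protonation should occur on the α face, anti to the angular CH3-16 that A(1,2) strain and the ring C tether hold pseudoaxial, to give the trans ring fusion.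

**Step 8**
Reactants: 15 (2E,4aS,9aS)-2-(2,2-dimethoxyethylidene)-4a,7-dimethyl-2,3,4,4a,5,8,9,9a-octahydro-1H-benzo[7]annulen-1-one
Product: 18 [(2S,4aS,9aS)-2-(2,2-dimethoxyethyl)-4a,7-dimethyl-1-oxo-2,3,4,4a,5,8,9,9a-octahydro-1H-benzo[7]annulen-2-yl]methyl acetate, via lithium enolate 16 (not isolated), via lithium aldolate 17 (not isolated)
Conditions: LiBH(s-Bu)3, THF, −78 °C; CH2O (monomer in THF), −78 → −40 °C; then Ac2O, −40 → 0 °C
Reagents that add atoms: formaldehyde, C=O; acetic anhydride, CC(=O)OC(C)=O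
Why: Reductive aldol reaction in which 1,4-hydride delivery to the s-cis alkylidene ketone gives the C-4/C-9 enolate 16 regiospecifically, formaldehyde attacks C-9 axially from the α face of the conformationally locked trans-fused enolate (chair-like transition state, syn-axial only to hydrogens) to set the quaternary centre with C-17 α, and Ac2O traps aldolate 17 before retro-aldol loss of formaldehyde.

**Step 9**
Reactants: 18 [(2S,4aS,9aS)-2-(2,2-dimethoxyethyl)-4a,7-dimethyl-1-oxo-2,3,4,4a,5,8,9,9a-octahydro-1H-benzo[7]annulen-2-yl]methyl acetate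
Product: 19 [(1R,2S,4aS,9aS)-2-(2,2-dimethoxyethyl)-1-ethynyl-1-hydroxy-4a,7-dimethyl-2,3,4,4a,5,8,9,9a-octahydro-1H-benzo[7]annulen-2-yl]methyl acetate
Conditions: HC≡CMgBr, LaCl3·2LiCl (0.3 equiv), THF, −20 → 0 °C; aq. NH4Cl
Reagents that add atoms: ethynylmagnesium bromide, C#C[Mg]Br
Why: Lewis acid-promoted Grignard 1,2-addition of the slim, weakly basic alkynyl nucleophile, which is unreactive towards the acetate at this temperature, should occur equatorially from the α face because axial β attack is blocked by the syn-axial CH3-16, giving the axial 4β tertiary alcohol.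

**Step 10**
Reactants: 19 [(1R,2S,4aS,9aS)-2-(2,2-dimethoxyethyl)-1-ethynyl-1-hydroxy-4a,7-dimethyl-2,3,4,4a,5,8,9,9a-octahydro-1H-benzo[7]annulen-2-yl]methyl acetate
Product: 21 [(1S,2S,4aS,9aS)-2-(2,2-dimethoxyethyl)-1-hydroxy-4a,7-dimethyl-1-(propa-1,2-dien-1-yl)-2,3,4,4a,5,8,9,9a-octahydro-1H-benzo[7]annulen-2-yl]methyl acetate, via propargylic amine 20 (not isolated)
Conditions: (CH2O)n, CuI (0.5 equiv), Cy2NH, 1,4-dioxane, reflux
Reagents that add atoms: paraformaldehyde (as formaldehyde), C=O
Why: Crabbé homologation in which copper-mediated Mannich condensation of the terminal alkyne with formaldehyde and the secondary amine gives 20, whose copper complex undergoes 1,5-hydride transfer with loss of the imine to give the terminal allene, a process that tolerates free propargylic hydroxyl groups and touches no stereocentre (the descriptor at C-1 changes only through ligand priorities).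

**Step 11**
Reactants: 21 [(1S,2S,4aS,9aS)-2-(2,2-dimethoxyethyl)-1-hydroxy-4a,7-dimethyl-1-(propa-1,2-dien-1-yl)-2,3,4,4a,5,8,9,9a-octahydro-1H-benzo[7]annulen-2-yl]methyl acetate
Product: 24 [(1S,2S,4aS,9aS)-4a,7-dimethyl-2-(2-oxoethyl)-1-(propa-1,2-dien-1-yl)-1-(trimethylsilyloxy)-2,3,4,4a,5,8,9,9a-octahydro-1H-benzo[7]annulen-2-yl]methyl acetate, via silyl ether acetal 22 (not isolated), via bipyridinium salt 23 (not isolated)
Conditions: Me3SiOTf (3 equiv), 2,2′-bipyridyl (4 equiv), CH2Cl2, 0 °C → rt; then H2O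
Reagents that add atoms: trimethylsilyl trifluoromethanesulfonate, C[Si](C)(C)OS(=O)(=O)C(F)(F)F; water, O
Why: Silyl triflate/pyridine-base acetal cleavage in which the reagent first silylates the tertiary alcohol and then converts the dimethyl acetal into salt 23 (the base intercepts the oxocarbenium ion before the allene can), which water hydrolyses to the aldehyde under non-acidic conditions that spare the allene, the acetate and the hindered silyl ether.

**Step 12**
Reactants: 24 [(1S,2S,4aS,9aS)-4a,7-dimethyl-2-(2-oxoethyl)-1-(propa-1,2-dien-1-yl)-1-(trimethylsilyloxy)-2,3,4,4a,5,8,9,9a-octahydro-1H-benzo[7]annulen-2-yl]methyl acetate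
Product: 27 (2βH,3βH,5αH)-17-acetoxy-4β-hydroxycyatha-12,18(19)-dien-20,2-olide, via oxamolybdacycle 25 (not isolated), via silyl ether lactone 26 (not isolated)
Conditions: Mo(CO)6 (1.2 equiv), DMSO (10 equiv), toluene, 100 °C; then HF·pyridine, THF, 0 °C
Reagents that add atoms: molybdenum hexacarbonyl (source of CO), [Mo].[C-]#[O+].[C-]#[O+].[C-]#[O+].[C-]#[O+].[C-]#[O+].[C-]#[O+]
Why: DMSO-labilised Mo(CO)6 binds the aldehyde and the proximal C-3=C-18 π bond of the allene and couples them oxidatively (zerovalent to divalent molybdenum), forming the C-2–C-3 bond and oxamolybdacycle 25; CO insertion into its Mo–C-18 bond and C–O reductive elimination then release the lactone, so that three bonds and two rings are made at once. The closest known reaction type is the allenic hetero-Pauson–Khand reaction, the cyclocarbonylation of 5,6-dienals to cis-fused bicyclic α-methylene-γ-butyrolactones. Ring A closes by 5-exo-trig attack of C-3 on the aldehyde carbon with the allene unit exocyclic to the new carbocycle, and the lactone ring closes by the [2+2+1] sequence, its last bond by reductive elimination from the metallacycle. The cis relation of O-2 and C-18 at the two new stereocentres is enforced by the five-membered metallacycle, and their α orientation by the face on which the metal engages the allene–aldehyde pair. This needs α-face selectivity: the β face of the nascent ring A is covered by the axial C-4 trimethylsilyloxy group, which the syn-axial CH3-16 pushes over ring A, whereas the α face carries only the C-9 CH2OAc arm, 1,3 to both reacting carbons and free to turn its acetate away. Silylation of O-4 also prevents lactol formation and hydroxyl-directed delivery to the β face, the ring C alkene and the acetate are inert to Mo(CO)6, and HF·pyridine finally cleaves the hindered tertiary silyl ether in the same flask.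

**Step 13**
Reactants: 27 (2βH,3βH,5αH)-17-acetoxy-4β-hydroxycyatha-12,18(19)-dien-20,2-olide
Product: 28 (2βH,3βH,5αH)-17-acetoxy-12α,13α-epoxy-4β-hydroxycyath-18(19)-en-20,2-olide (CNP0214540.1)
Conditions: mCPBA, NaHCO3, CH2Cl2, 0 °C
Reagents that add atoms: mCPBA (3-chloroperoxybenzoic acid), OOC(=O)c1cccc(Cl)c1
Why: Prilezhaev epoxidation in which the buffered peracid attacks the electron-rich trisubstituted ring C alkene in preference to the electron-poor α-methylene lactone, from the α face opposite the angular CH3-16 that shields the β face of ring C, to give the 12α,13α-epoxide.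

**Compound list**

1 | 3-methylbut-3-en-1-ol | CC(=C)CCO | starting material
2 | 4-iodo-2-methylbut-1-ene | CC(=C)CCI | intermediate
3 | 3-ethoxycyclohex-2-en-1-one | CCOC1=CC(=O)CCC1 | starting material
4 | allylmagnesium bromide (prop-2-en-1-ylmagnesium bromide) | C=CC[Mg]Br | starting material
5 | 3-ethoxy-1-(prop-2-en-1-yl)cyclohex-2-en-1-ol (racemic, not isolated) | CCOC1=CC(O)(CC=C)CCC1 | intermediate
6 | 3-(prop-2-en-1-yl)cyclohex-2-en-1-one | C=CCC1=CC(=O)CCC1 | intermediate
7 | (3S)-3-methyl-3-(prop-2-en-1-yl)cyclohexan-1-one | O=C1CCC[C@@](C)(CC=C)C1 | intermediate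
8 | 2,2-dimethoxyacetaldehyde | COC(OC)C=O | starting material
9 | (5S)-2-(1-hydroxy-2,2-dimethoxyethyl)-5-methyl-5-(prop-2-en-1-yl)cyclohexan-1-one, lithium alkoxide in the flask, mixture at the two new centres (not isolated) | O=C1C(C(O)C(OC)OC)CC[C@@](C)(CC=C)C1 | intermediate
10 | methanesulfonate of 9 (not isolated) | O=C1C(C(OS(C)(=O)=O)C(OC)OC)CC[C@@](C)(CC=C)C1 | intermediate
11 | (2E,5S)-2-(2,2-dimethoxyethylidene)-5-methyl-5-(prop-2-en-1-yl)cyclohexan-1-one | O=C1/C(=C/C(OC)OC)CC[C@@](C)(CC=C)C1 | intermediate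
12 | (2E,5S)-2-(2,2-dimethoxyethylidene)-5-methyl-6-(3-methylbut-3-en-1-yl)-5-(prop-2-en-1-yl)cyclohexan-1-one, both C-6 epimers | O=C1/C(=C/C(OC)OC)CC[C@@](C)(CC=C)C1CCC(C)=C | intermediate
13 | (2E,4aS)-2-(2,2-dimethoxyethylidene)-4a,7-dimethyl-2,3,4,4a,5,8,9,9a-octahydro-1H-benzo[7]annulen-1-one, both 9a epimers | O=C1/C(=C/C(OC)OC)CC[C@@]2(C)CC=C(C)CCC12 | intermediate
14 | lithium dienolate of 13 (O–Li on C-4, C-4=C-5 double bond, C-5 trigonal, C-6 unchanged; not isolated) | [Li]OC1=C2CCC(C)=CC[C@]2(C)CC/C1=C\C(OC)OC | intermediate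
15 | (2E,4aS,9aS)-2-(2,2-dimethoxyethylidene)-4a,7-dimethyl-2,3,4,4a,5,8,9,9a-octahydro-1H-benzo[7]annulen-1-one (trans-fused, H-5 anti to CH3-16) | O=C1/C(=C/C(OC)OC)CC[C@@]2(C)CC=C(C)CC[C@H]12 | intermediate
16 | lithium (4aS,9aS)-2-(2,2-dimethoxyethyl)-4a,7-dimethyl-4,4a,5,8,9,9a-hexahydro-3H-benzo[7]annulen-1-olate (not isolated) | [Li]OC1=C(CC(OC)OC)CC[C@@]2(C)CC=C(C)CC[C@H]12 | intermediate
17 | lithium alkoxide of (2S,4aS,9aS)-2-(2,2-dimethoxyethyl)-2-(hydroxymethyl)-4a,7-dimethyl-2,3,4,4a,5,8,9,9a-octahydro-1H-benzo[7]annulen-1-one (not isolated) | O=C1[C@](CO[Li])(CC(OC)OC)CC[C@@]2(C)CC=C(C)CC[C@H]12 | intermediate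
18 | [(2S,4aS,9aS)-2-(2,2-dimethoxyethyl)-4a,7-dimethyl-1-oxo-2,3,4,4a,5,8,9,9a-octahydro-1H-benzo[7]annulen-2-yl]methyl acetate (CH2OAc cis to H-5, trans to CH3-16) | O=C1[C@](COC(C)=O)(CC(OC)OC)CC[C@@]2(C)CC=C(C)CC[C@H]12 | intermediate
19 | [(1R,2S,4aS,9aS)-2-(2,2-dimethoxyethyl)-1-ethynyl-1-hydroxy-4a,7-dimethyl-2,3,4,4a,5,8,9,9a-octahydro-1H-benzo[7]annulen-2-yl]methyl acetate (OH cis to CH3-16) | C#C[C@@]1(O)[C@](COC(C)=O)(CC(OC)OC)CC[C@@]2(C)CC=C(C)CC[C@H]12 | intermediate
20 | 1-[3-(dicyclohexylamino)prop-1-yn-1-yl] analogue of 19 (Mannich base, not isolated) | C1CCCCC1N(CC#C[C@@]1(O)[C@](COC(C)=O)(CC(OC)OC)CC[C@@]2(C)CC=C(C)CC[C@H]12)C1CCCCC1 | intermediate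
21 | [(1S,2S,4aS,9aS)-2-(2,2-dimethoxyethyl)-1-hydroxy-4a,7-dimethyl-1-(propa-1,2-dien-1-yl)-2,3,4,4a,5,8,9,9a-octahydro-1H-benzo[7]annulen-2-yl]methyl acetate | C=C=C[C@@]1(O)[C@](COC(C)=O)(CC(OC)OC)CC[C@@]2(C)CC=C(C)CC[C@H]12 | intermediate
22 | trimethylsilyl ether of 21 (not isolated) | C=C=C[C@@]1(O[Si](C)(C)C)[C@](COC(C)=O)(CC(OC)OC)CC[C@@]2(C)CC=C(C)CC[C@H]12 | intermediate
23 | N-(1-methoxyalkyl)-2,2′-bipyridinium triflate derived from 22 at C-2 (mixture at C-2, not isolated) | C=C=C[C@@]1(O[Si](C)(C)C)[C@](COC(C)=O)(CC(OC)[n+]2ccccc2-c2ccccn2)CC[C@@]2(C)CC=C(C)CC[C@H]12.[O-]S(=O)(=O)C(F)(F)F | intermediate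
24 | [(1S,2S,4aS,9aS)-4a,7-dimethyl-2-(2-oxoethyl)-1-(propa-1,2-dien-1-yl)-1-(trimethylsilyloxy)-2,3,4,4a,5,8,9,9a-octahydro-1H-benzo[7]annulen-2-yl]methyl acetate | C=C=C[C@@]1(O[Si](C)(C)C)[C@](COC(C)=O)(CC=O)CC[C@@]2(C)CC=C(C)CC[C@H]12 | intermediate
25 | tetracarbonyl oxamolybdacycle (Mo bound to O-2 and C-18, C-2–C-3 bond formed, divalent molybdenum; not isolated) | C=C1[Mo]O[C@H]2C[C@]3(COC(C)=O)CC[C@@]4(C)CC=C(C)CC[C@@H]4[C@@]3(O[Si](C)(C)C)[C@@H]12.[C-]#[O+].[C-]#[O+].[C-]#[O+].[C-]#[O+] | intermediate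
26 | (2βH,3βH,5αH)-17-acetoxy-4β-(trimethylsilyloxy)cyatha-12,18(19)-dien-20,2-olide (not isolated) | C=C1C(=O)O[C@H]2C[C@]3(COC(C)=O)CC[C@@]4(C)CC=C(C)CC[C@@H]4[C@@]3(O[Si](C)(C)C)[C@@H]12 | intermediate
27 | (2βH,3βH,5αH)-17-acetoxy-4β-hydroxycyatha-12,18(19)-dien-20,2-olide | C=C1C(=O)O[C@H]2C[C@]3(COC(C)=O)CC[C@@]4(C)CC=C(C)CC[C@@H]4[C@@]3(O)[C@@H]12 | intermediate
28 | (2βH,3βH,5αH)-17-acetoxy-12α,13α-epoxy-4β-hydroxycyath-18(19)-en-20,2-olide (CNP0214540.1) | C=C1C(=O)O[C@H]2C[C@]3(COC(C)=O)CC[C@@]4(C)C[C@H]5O[C@@]5(C)CC[C@@H]4[C@@]3(O)[C@@H]12 | target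

**Step count and risks**

Total step count: 13. Longest linear sequence: 12 steps (3 to 28, steps 2 to 13); step 1 is a one-step side branch that supplies iodide 2.

Steps most likely to fail:

1. Step 12 (key step). The oxidative coupling of the two neopentyl-type π systems may stall, or the metal may engage the β face so that the lactone forms cis to the silyl ether. Fallback, from 24 back to 26: the same C-2–C-3 ring closure is made by an allylmetal addition and the lactone by a separate carbonylation. Palladium-catalysed distannylation of the allene with Bu3Sn–SnBu3 ([PdCl(η3-C3H5)]2, THF, rt) puts tin on C-18 and C-19, and the allylstannane part adds through C-3 to the C-2 aldehyde in the same flask to give the cis-cyclopentanol 17-acetoxy-18-(tributylstannyl)-4β-(trimethylsilyloxy)-20-norcyatha-12,18(19)-dien-2α-ol F1. Iododestannylation (I2, CH2Cl2, 0 °C) gives 17-acetoxy-18-iodo-4β-(trimethylsilyloxy)-20-norcyatha-12,18(19)-dien-2α-ol F2. Carbonylative lactonisation with zerovalent palladium (Pd(PPh3)4, CO 1 atm, Et3N, MeCN, 60 °C) gives 26, which is desilylated to 27 as in step 12.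

2. Step 7. Protonation of dienolate 14 may lack facial selectivity and leave the cis ring fusion. Fallback, from 13 back to 15: thermodynamic epimerisation with separation replaces kinetic protonation. Mixture 13 is equilibrated at C-5, its only epimerisable centre (DBU, toluene, 60 °C; the two ring fusions are expected to be close in energy). Ketone 15 is separated by chromatography from the cis-fused ketone (2E,4aS,9aR)-2-(2,2-dimethoxyethylidene)-4a,7-dimethyl-2,3,4,4a,5,8,9,9a-octahydro-1H-benzo[7]annulen-1-one F3, and F3 is returned to the equilibration until the material is converged on 15.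

3. Step 8. Hydride may add 1,2 to the carbonyl group in competition with conjugate delivery, or aldolate 17 may lose formaldehyde by retro-aldol cleavage before it is acylated. Fallback, from 15 back to 18: the enolate is first secured as a silyl enol ether by copper hydride-catalysed conjugate hydrosilylation ([(Ph3P)CuH]6 cat., Et3SiH, toluene, rt), which gives {[(4aS,9aS)-2-(2,2-dimethoxyethyl)-4a,7-dimethyl-4,4a,5,8,9,9a-hexahydro-3H-benzo[7]annulen-1-yl]oxy}triethylsilane F4. Mukaiyama-type hydroxymethylation (aqueous formaldehyde, Yb(OTf)3 cat., THF, rt), again from the axial α face, gives (2S,4aS,9aS)-2-(2,2-dimethoxyethyl)-2-(hydroxymethyl)-4a,7-dimethyl-2,3,4,4a,5,8,9,9a-octahydro-1H-benzo[7]annulen-1-one F5. Acetylation (Ac2O, pyridine, DMAP, 0 °C) gives 18.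

**Further compounds**

F1 | step 12 | 17-acetoxy-18-(tributylstannyl)-4β-(trimethylsilyloxy)-20-norcyatha-12,18(19)-dien-2α-ol | O[C@H]1C[C@]2(COC(C)=O)CC[C@@]3(C)CC=C(C)CC[C@@H]3[C@@]2(O[Si](C)(C)C)[C@H]1C(=C)[Sn](CCCC)(CCCC)CCCC
F2 | step 12 | 17-acetoxy-18-iodo-4β-(trimethylsilyloxy)-20-norcyatha-12,18(19)-dien-2α-ol | O[C@H]1C[C@]2(COC(C)=O)CC[C@@]3(C)CC=C(C)CC[C@@H]3[C@@]2(O[Si](C)(C)C)[C@H]1C(=C)I
F3 | step 7 | (2E,4aS,9aR)-2-(2,2-dimethoxyethylidene)-4a,7-dimethyl-2,3,4,4a,5,8,9,9a-octahydro-1H-benzo[7]annulen-1-one | O=C1/C(=C/C(OC)OC)CC[C@@]2(C)CC=C(C)CC[C@@H]12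
F4 | step 8 | {[(4aS,9aS)-2-(2,2-dimethoxyethyl)-4a,7-dimethyl-4,4a,5,8,9,9a-hexahydro-3H-benzo[7]annulen-1-yl]oxy}triethylsilane | CC[Si](CC)(CC)OC1=C(CC(OC)OC)CC[C@@]2(C)CC=C(C)CC[C@H]12
F5 | step 8 | (2S,4aS,9aS)-2-(2,2-dimethoxyethyl)-2-(hydroxymethyl)-4a,7-dimethyl-2,3,4,4a,5,8,9,9a-octahydro-1H-benzo[7]annulen-1-one | O=C1[C@](CO)(CC(OC)OC)CC[C@@]2(C)CC=C(C)CC[C@H]12
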